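Atom labels used for every compound: five-membered ring C1(Me)–C2–C3(OAc)–C4(OH, iPr)–C5(H); seven-membered ring C1–C10(OH)–C9–C8(Me)=C7–C6(O-aroyl)–C5; β is the face of the C1 methyl.
Retrosynthesis, in order: the acetate and both silyl groups; the C3–O and C4–O bonds (to a C3=C4 alkene); the C6–O acyl bond; the C4–isopropyl bond (to the enol triflate of a C4 ketone); the C8–methyl bond and the C7=C8 unsaturation (to a C6 ketone).
Last cut: the ring-fusion bond C1–C5; putting C1 back on C6 turns the cis-hydroazulen-6-one into a trans-decalin-5,6-diol 5-mesylate.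
Feature that allows this: C1–C5 links the methyl-bearing quaternary C1 to a CH whose neighbour C6 in the seven-membered ring carries oxygen, and C4 and C10 are oxygenated too, so the decalin (ring A = C1, C10, C9, C8, C7, C6; ring B = C1 to C6) is the α-face diol of a twice-reduced (S)-Wieland–Miescher ketone.
Forward: both six-membered rings are bought; one 1,2-shift contracts ring B to the cyclopentane and expands ring A to the cycloheptanone; the seven-membered ring is finished first (enone, methyl, C6 alcohol), the five-membered ring last (isopropyl alkene, C6 ester, cis-diol, acetate).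
Stereochemistry: C1 from the starting ketone; C10 by hydride anti to the angular methyl; C5 by inversion in the shift, the diol face being set by osmylation anti to the methyl; C6, C3 and C4 by attack on the convex β face of the cis-fused bicycle.

Key step: step 7

Assumption: hydride (step 10) and OsO4 (step 19) are taken to attack the cis-fused hydroazulene on its convex β face, as the shape of the bicycle suggests. TBS = tert-butyldimethylsilyl, TES = triethylsilyl, TIPS = triisopropylsilyl, PMB = 4-methoxybenzyl.

Step 1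
Reactants: 1 (S)-Wieland–Miescher ketone
Product: 2 10β-hydroxy enone, (4aS,5S)-5-hydroxy-4a-methyl-4,4a,5,6,7,8-hexahydronaphthalen-2(3H)-one
Conditions: NaBH4 (0.3 equiv), EtOH, −10 to 0 °C
Reagents that add atoms: none
Why: Chemoselective NaBH4 reduction of the saturated C10 ketone (the conjugated C4 carbonyl is less electrophilic) with hydride entering anti to the angular methyl should set the equatorial 10β-hydroxyl cis to that methyl.

Step 2
Reactants: 2 10β-hydroxy enone
Product: 3 10β-TBS-oxy enone
Conditions: TBSCl, imidazole, DMF, 40 °C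
Reagents that add atoms: tert-butyldimethylsilyl chloride, CC(C)(C)[Si](C)(C)Cl
Why: Imidazole-promoted silylation of the secondary alcohol gives an ether that should survive every base, hydride and oxidant used before the final fluoride step, and no stereocentre is touched.

Step 3
Reactants: 3 10β-TBS-oxy enone
Product: 4 Δ5-octalin-4β-ol (10β-OTBS)
Conditions: NaBH4, CeCl3·7H2O, MeOH, −78 to −20 °C
Reagents that add atoms: none
Why: Luche reduction adds hydride 1,2 to the enone, axially on the α face anti to the angular methyl, which should set the pseudo-equatorial 4β-allylic alcohol.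

Step 4
Reactants: 4 Δ5-octalin-4β-ol
Product: 6 Δ5-octalin 4β-PMB ether 10β-TBS ether, via sodium C4-alkoxide 5 (not isolated)
Conditions: NaH, THF–DMF, 0 °C; then 4-methoxybenzyl chloride, Bu4NI (cat.), 0 °C to rt
Reagents that add atoms: 4-methoxybenzyl chloride, COc1ccc(CCl)cc1
Why: Williamson ether synthesis turns the C4 oxygen into an ether that cannot serve as an alkoxide donor in step 7 and can later be removed oxidatively beside silyl ethers.

Step 5
Reactants: 6 Δ5-octalin 4β-PMB ether 10β-TBS ether
Product: 7 trans-decalin-5α,6α-diol (4β-OPMB, 10β-OTBS)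
Conditions: OsO4 (5 mol %), N-methylmorpholine N-oxide, acetone–H2O, rt to 40 °C
Reagents that add atoms: OsO4 (catalytic oxygen carrier), O=[Os](=O)(=O)=O; N-methylmorpholine N-oxide, C[N+]1([O-])CCOCC1; water, O
Why: Upjohn dihydroxylation adds both oxygens syn to the trisubstituted C5=C6 alkene from the α face, anti to the angular 1β-methyl and to the allylic 4β-ether, which sets C5 and C6 and makes the ring fusion trans.

Step 6
Reactants: 7 trans-decalin-5α,6α-diol
Product: 8 trans-decalin-5α,6α-diol 5-mesylate (C6–OH free)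
Conditions: MsCl, Et3N, CH2Cl2, −10 to 0 °C
Reagents that add atoms: methanesulfonyl chloride, CS(=O)(=O)Cl
Why: Sulfonylation through the sulfene should take the secondary equatorial C5 hydroxyl and leave the tertiary angular C6 hydroxyl free, the arrangement the pinacol-type shift needs.

Step 7
Reactants: 8 trans-decalin-5α,6α-diol 5-mesylate
Product: 10 cis-hydroazulen-6-one (1β-Me 5β-H 4β-OPMB 10β-OTBS), via potassium C6-alkoxide 9 (not isolated)
Conditions: KOtBu (1.0 equiv), tBuOH–THF, 0 °C to rt; quench with pH 7 buffer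
Reagents that add atoms: none
Why: KOtBu deprotonates the angular C6 hydroxyl, and the alkoxide 9 pushes the C6–C1 σ bond, which lies antiperiplanar to the equatorial C5–OMs bond of the rigid trans-decalin, onto C5 as mesylate leaves, so that C6 becomes the ketone in one concerted 1,2-shift. The closest known reaction type is the base-promoted pinacol-type (semipinacol) rearrangement of vicinal diol monosulfonates, which is established for decalin-1,2-diol monosulfonates giving hydroazulenones. Neither ring is closed from an open chain: the cyclopentane C1–C2–C3–C4–C5 arises by contraction of ring B when C1 bonds to C5, and the cycloheptanone C1–C10–C9–C8–C7–C6–C5 by expansion of ring A when C5 is inserted between C6 and C1. The only new stereocentre, C5, is set by inversion at the migration terminus (C1 enters anti to the departing α-mesylate and keeps its own configuration), which places the C5 hydrogen β and makes the ring fusion cis. The step needs migration of C1 and not of C7 or C3, and no epoxide: C7 is gauche to the leaving group, the C4 oxygen is an ether without alkoxide push, and the cis-diol geometry forbids backside attack by oxygen. One equivalent of base is consumed as potassium methanesulfonate, so little base should remain to enolise the new ketone toward C5, which protects the cis fusion and the β-placed C4 ether.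

Step 8
Reactants: 10 cis-hydroazulen-6-one
Product: 12 hydroazul-7-en-6-one (4β-OPMB 10β-OTBS), via C6 trimethylsilyl enol ether 11 (not isolated)
Conditions: LiN(iPr)2, TMSCl, THF, −78 °C; then Pd(OAc)2 (1.1 equiv), MeCN, rt
Reagents that add atoms: none
Why: Kinetic deprotonation by lithium diisopropylamide at the C7 methylene (the hindered C5 methine is left alone, so C5 and the β-ether are not endangered) gives the Δ6 silyl enol ether, and its Saegusa–Ito oxidation with Pd(OAc)2 should install the C7=C8 enone.

Step 9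
Reactants: 12 hydroazul-7-en-6-one
Product: 14 8-methylhydroazul-7-en-6-one (4β-OPMB 10β-OTBS), via 8-methyl C6 trimethylsilyl enol ether 13 (not isolated)
Conditions: Me2CuLi (from MeLi and CuI), TMSCl, THF, −78 °C; then Pd(OAc)2 (1.1 equiv), MeCN, rt to 40 °C
Reagents that add atoms: lithium dimethylcuprate, [Li+].C[Cu-]C
Why: TMSCl-accelerated conjugate addition of Me2CuLi delivers the methyl to C8 and traps the enolate regiospecifically, and a second Saegusa–Ito oxidation removes the C8 hydrogen, so the transient C8 stereocentre is of no consequence.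

Step 10
Reactants: 14 8-methylhydroazul-7-en-6-one
Product: 15 8-methylhydroazul-7-en-6α-ol (4β-OPMB, 10β-OTBS)
Conditions: NaBH4, CeCl3·7H2O, MeOH, −78 °C
Reagents that add atoms: none
Why: Luche reduction gives 1,2-addition only, and hydride is expected to enter on the convex β face of the cis-fused bicycle (the side of the C5 hydrogen, away from the five-membered ring), which sets the 6α-alcohol.

Step 11
Reactants: 15 8-methylhydroazul-7-en-6α-ol
Product: 16 6α-TES ether (4β-OPMB, 10β-OTBS)
Conditions: TESCl, imidazole, DMF, 0 °C to rt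
Reagents that add atoms: triethylsilyl chloride, CC[Si](Cl)(CC)CC
Why: Silylation masks the allylic C6 alcohol as a group that is a poor leaving group in the enolate step, is inert to Pd(OAc)2 and iPrZnCl in step 15 and can later be removed beside the TBS ether.

Step 12
Reactants: 16 6α-TES ether
Product: 17 hydroazulen-4β-ol (6α-OTES, 10β-OTBS)
Conditions: DDQ, CH2Cl2–pH 7 buffer, 0 °C
Reagents that add atoms: none
Why: Oxidative cleavage of the 4-methoxybenzyl ether by DDQ (benzylic hydride abstraction, then hydrolysis) is selective for the electron-rich benzyl ether and should leave both silyl ethers and the alkene untouched.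

Step 13
Reactants: 17 hydroazulen-4β-ol
Product: 18 hydroazulen-4-one (6α-OTES, 10β-OTBS)
Conditions: Dess–Martin periodinane, pyridine, CH2Cl2, 0 °C to rt
Reagents that add atoms: none
Why: Dess–Martin oxidation under buffered, non-enolising conditions should give the cyclopentanone without epimerising C5 or eliminating the β-silyloxy group.

Step 14
Reactants: 18 hydroazulen-4-one
Product: 20 C3=C4 enol triflate (6α-OTES 10β-OTBS), via lithium C3-enolate 19 (not isolated)
Conditions: LiN(iPr)2, THF, −78 °C (ketone added to the base); then N-(5-chloro-2-pyridyl)bis(trifluoromethanesulfonimide), −78 to −40 °C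
Reagents that add atoms: N-(5-chloro-2-pyridyl)bis(trifluoromethanesulfonimide), FC(F)(F)S(=O)(=O)N(c1ccc(Cl)cn1)S(=O)(=O)C(F)(F)F
Why: Kinetic enolisation with lithium diisopropylamide removes a proton from the C3 methylene and not from the hindered ring-fusion C5, and O-sulfonylation of the enolate by the pyridyl triflimide fixes the C3=C4 enol triflate.

Step 15
Reactants: 20 C3=C4 enol triflate; 21 isopropylmagnesium chloride
Product: 22 4-isopropylhydroazula-3,7-diene (6α-OTES, 10β-OTBS)
Conditions: 21, ZnCl2, THF, 0 °C (gives iPrZnCl); then 20, Pd(OAc)2 (3 mol %), CPhos (6 mol %), THF–toluene, rt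
Reagents that add atoms: none
Why: Negishi cross-coupling of the alkenyl triflate with the secondary alkylzinc reagent, with a biarylphosphine ligand that favours reductive elimination over β-hydride elimination, should form the C4–isopropyl bond while silyl ethers and both alkenes stay inert.

Step 16
Reactants: 22 4-isopropylhydroazula-3,7-diene 6α-TES ether
Product: 23 4-isopropylhydroazula-3,7-dien-6α-ol (10β-OTBS)
Conditions: PPTS (cat.), MeOH–CH2Cl2, 0 °C
Reagents that add atoms: none
Why: Mild acid-catalysed methanolysis cleaves the triethylsilyl ether far faster than the hindered secondary TBS ether and should free only the C6 hydroxyl.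

Step 17
Reactants: 24 4-hydroxybenzoic acid
Product: 26 4-(triisopropylsilyloxy)benzoic acid, via bis-silylated acid 25 (not isolated)
Conditions: TIPSCl (2.2 equiv), imidazole, DMF, rt; then AcOH–THF–H2O, rt
Reagents that add atoms: triisopropylsilyl chloride, CC(C)[Si](Cl)(C(C)C)C(C)C
Why: Silylation of both acidic hydroxyls followed by hydrolysis of the labile silyl ester, which leaves the aryl silyl ether, gives the acid in a form whose phenol cannot be acylated in steps 18 and 20.

Step 18
Reactants: 23 4-isopropylhydroazula-3,7-dien-6α-ol; 26 4-(triisopropylsilyloxy)benzoic acid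
Product: 27 6α-[4-(triisopropylsilyloxy)benzoyloxy]-4-isopropylhydroazula-3,7-diene (10β-OTBS)
Conditions: DCC, DMAP, CH2Cl2, rt
Reagents that add atoms: none
Why: Steglich esterification (carbodiimide activation, DMAP acyl transfer) acylates the allylic C6 alcohol with retention, since the C6–O bond is not broken.

Step 19
Reactants: 27 6α-aroyloxy diene
Product: 28 3β,4β-diol (4α-isopropyl, 6α-aroyloxy, 10β-OTBS, C7=C8 intact)
Conditions: OsO4 (5 mol %), N-methylmorpholine N-oxide, acetone–H2O, 0 °C to rt
Reagents that add atoms: OsO4 (catalytic oxygen carrier), O=[Os](=O)(=O)=O; N-methylmorpholine N-oxide, C[N+]1([O-])CCOCC1; water, O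
Why: In this Upjohn dihydroxylation the C3=C4 cyclopentene is the more electron-rich alkene because C7=C8 is deactivated by its allylic aroyloxy group, and OsO4 adds syn on the convex β face, anti to the C5–C6 bond, which should set the 3β- and 4β-hydroxyls with the isopropyl group α.

Step 20
Reactants: 28 3β,4β-diol
Product: 29 3β-acetate (4β-OH, 6α-aroyloxy, 10β-OTBS)
Conditions: Ac2O, pyridine, DMAP (cat.), CH2Cl2, 0 °C to rt
Reagents that add atoms: acetic anhydride, CC(=O)OC(C)=O
Why: DMAP-catalysed acylation should take the secondary C3 hydroxyl and leave the tertiary C4 hydroxyl, while the phenol and the C10 oxygen are masked as silyl ethers.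

Step 21
Reactants: 29 3β-acetate
Product: 30 CNP0146780.2
Conditions: Bu4NF, AcOH, THF, rt to 40 °C
Reagents that add atoms: none
Why: Fluoride-mediated desilylation cleaves both the aryl triisopropylsilyl ether and the C10 TBS ether, and the acetic acid buffer should keep the medium from hydrolysing or shifting the two esters.

Compound list
1 | (S)-Wieland–Miescher ketone, (8aS)-8a-methyl-3,4,8,8a-tetrahydronaphthalene-1,6(2H,7H)-dione | C[C@]12CCC(=O)C=C1CCCC2=O | starting material
2 | (4aS,5S)-5-hydroxy-4a-methyl-4,4a,5,6,7,8-hexahydronaphthalen-2(3H)-one; 10β-OH cis to the methyl | C[C@]12CCC(=O)C=C1CCC[C@@H]2O | intermediate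
3 | 10β-TBS ether of 2 | C[C@]12CCC(=O)C=C1CCC[C@@H]2O[Si](C)(C)C(C)(C)C | intermediate
4 | Δ5-octalin-4β-ol with 1β-methyl and 10β-OTBS (allylic alcohol, all three substituents β) | C[C@]12CC[C@H](O)C=C1CCC[C@@H]2O[Si](C)(C)C(C)(C)C | intermediate
5 | sodium C4-alkoxide of 4 | C[C@]12CC[C@H]([O-])C=C1CCC[C@@H]2O[Si](C)(C)C(C)(C)C.[Na+] | intermediate (not isolated)
6 | 4β-PMB ether of 4 | C[C@]12CC[C@H](OCc3ccc(OC)cc3)C=C1CCC[C@@H]2O[Si](C)(C)C(C)(C)C | intermediate
7 | trans-decalin-5α,6α-diol: 1β-Me, 4β-OPMB, 5α-OH, angular 6α-OH, 10β-OTBS | C1C[C@]2(C)[C@@H](O[Si](C)(C)C(C)(C)C)CCC[C@@]2(O)[C@H](O)[C@H]1OCc1ccc(OC)cc1 | intermediate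
8 | 5α-methanesulfonate of 7, angular 6α-OH free | C1C[C@]2(C)[C@@H](O[Si](C)(C)C(C)(C)C)CCC[C@@]2(O)[C@H](OS(C)(=O)=O)[C@H]1OCc1ccc(OC)cc1 | intermediate
9 | potassium C6-alkoxide of 8 | C1C[C@]2(C)[C@@H](O[Si](C)(C)C(C)(C)C)CCC[C@@]2([O-])[C@H](OS(C)(=O)=O)[C@H]1OCc1ccc(OC)cc1.[K+] | intermediate (not isolated)
10 | cis-fused hydroazulen-6-one: 1β-Me, 5β-H, 4β-OPMB, 10β-OTBS | C1C[C@]2(C)[C@@H](O[Si](C)(C)C(C)(C)C)CCCC(=O)[C@@H]2[C@H]1OCc1ccc(OC)cc1 | intermediate
11 | C6=C7 trimethylsilyl enol ether of 10 | C1C[C@]2(C)[C@@H](O[Si](C)(C)C(C)(C)C)CCC=C(O[Si](C)(C)C)[C@@H]2[C@H]1OCc1ccc(OC)cc1 | intermediate (not isolated)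
12 | C7=C8 enone: cis-hydroazul-7-en-6-one, 4β-OPMB, 10β-OTBS | C1C[C@]2(C)[C@@H](O[Si](C)(C)C(C)(C)C)CC=CC(=O)[C@@H]2[C@H]1OCc1ccc(OC)cc1 | intermediate
13 | 8-methyl C6=C7 trimethylsilyl enol ether (C8 configuration not defined) | C1C[C@]2(C)[C@@H](O[Si](C)(C)C(C)(C)C)CC(C)C=C(O[Si](C)(C)C)[C@@H]2[C@H]1OCc1ccc(OC)cc1 | intermediate (not isolated)
14 | 8-methyl-cis-hydroazul-7-en-6-one, 4β-OPMB, 10β-OTBS | C1C[C@]2(C)[C@@H](O[Si](C)(C)C(C)(C)C)CC(C)=CC(=O)[C@@H]2[C@H]1OCc1ccc(OC)cc1 | intermediate
15 | 6α-allylic alcohol: 8-methylhydroazul-7-en-6α-ol, 4β-OPMB, 10β-OTBS | C1C[C@]2(C)[C@@H](O[Si](C)(C)C(C)(C)C)CC(C)=C[C@H](O)[C@@H]2[C@H]1OCc1ccc(OC)cc1 | intermediate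
16 | 6α-TES ether of 15 | C1C[C@]2(C)[C@@H](O[Si](C)(C)C(C)(C)C)CC(C)=C[C@H](O[Si](CC)(CC)CC)[C@@H]2[C@H]1OCc1ccc(OC)cc1 | intermediate
17 | 4β-alcohol: 6α-OTES, 10β-OTBS | C1C[C@]2(C)[C@@H](O[Si](C)(C)C(C)(C)C)CC(C)=C[C@H](O[Si](CC)(CC)CC)[C@@H]2[C@H]1O | intermediate
18 | 4-ketone: 6α-OTES, 10β-OTBS, 5β-H | C1C[C@]2(C)[C@@H](O[Si](C)(C)C(C)(C)C)CC(C)=C[C@H](O[Si](CC)(CC)CC)[C@@H]2C1=O | intermediate
19 | lithium C3=C4 enolate of 18 | C=1C[C@]2(C)[C@@H](O[Si](C)(C)C(C)(C)C)CC(C)=C[C@H](O[Si](CC)(CC)CC)[C@@H]2C=1[O-].[Li+] | intermediate (not isolated)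
20 | C3=C4 enol triflate (triflate on C4): 6α-OTES, 10β-OTBS | C=1C[C@]2(C)[C@@H](O[Si](C)(C)C(C)(C)C)CC(C)=C[C@H](O[Si](CC)(CC)CC)[C@@H]2C=1OS(=O)(=O)C(F)(F)F | intermediate
21 | isopropylmagnesium chloride | CC(C)[Mg]Cl | starting material
22 | 4-isopropyl-3,7-diene: 6α-OTES, 10β-OTBS | C=1C[C@]2(C)[C@@H](O[Si](C)(C)C(C)(C)C)CC(C)=C[C@H](O[Si](CC)(CC)CC)[C@@H]2C=1C(C)C | intermediate
23 | 4-isopropyl-3,7-dien-6α-ol, 10β-OTBS | C=1C[C@]2(C)[C@@H](O[Si](C)(C)C(C)(C)C)CC(C)=C[C@H](O)[C@@H]2C=1C(C)C | intermediate
24 | 4-hydroxybenzoic acid | OC(=O)c1ccc(O)cc1 | starting material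
25 | triisopropylsilyl 4-(triisopropylsilyloxy)benzoate | CC(C)[Si](C(C)C)(C(C)C)OC(=O)c1ccc(O[Si](C(C)C)(C(C)C)C(C)C)cc1 | intermediate (not isolated)
26 | 4-(triisopropylsilyloxy)benzoic acid | OC(=O)c1ccc(O[Si](C(C)C)(C(C)C)C(C)C)cc1 | intermediate
27 | 6α-[4-(triisopropylsilyloxy)benzoate] of 23 | C=1C[C@]2(C)[C@@H](O[Si](C)(C)C(C)(C)C)CC(C)=C[C@H](OC(=O)c3ccc(O[Si](C(C)C)(C(C)C)C(C)C)cc3)[C@@H]2C=1C(C)C | intermediate
28 | 3β,4β-diol: 4α-isopropyl, 6α-aroyloxy, 10β-OTBS, C7=C8 | O[C@H]1C[C@]2(C)[C@@H](O[Si](C)(C)C(C)(C)C)CC(C)=C[C@H](OC(=O)c3ccc(O[Si](C(C)C)(C(C)C)C(C)C)cc3)[C@@H]2[C@]1(O)C(C)C | intermediate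
29 | 3β-acetate of 28 | CC(=O)O[C@H]1C[C@]2(C)[C@@H](O[Si](C)(C)C(C)(C)C)CC(C)=C[C@H](OC(=O)c3ccc(O[Si](C(C)C)(C(C)C)C(C)C)cc3)[C@@H]2[C@]1(O)C(C)C | intermediate
30 | CNP0146780.2: 3β-acetoxy-4β,10β-dihydroxy-6α-(4-hydroxybenzoyloxy)-4α-isopropyl-1β,8-dimethyl-cis-hydroazul-7-ene (1S,3S,4R,5R,6S,10S in the labels used here) | CC(=O)O[C@H]1C[C@]2(C)[C@@H](O)CC(C)=C[C@H](OC(=O)c3ccc(O)cc3)[C@@H]2[C@]1(O)C(C)C | target

Total step count: 21 steps. Longest linear sequence: 20 steps (1 to 30 through steps 1–16 and 18–21); step 17 is a one-step side branch.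

Steps most likely to fail

Step 7. After the shift, any remaining alkoxide base could enolise the new ketone toward C5, which would epimerise the ring fusion or expel the C4 ether by β-elimination. The fallback replaces the alkoxide push under basic conditions by a Lewis-acid pull. It sets out from mesylate 8, which with Et2AlCl in CH2Cl2 at −78 °C should give the chloro(ethyl)aluminium C6-alkoxide F1 with loss of ethane. The aluminium centre then assists ionisation of the mesylate while the same C6–C1 bond migrates (organoaluminium-promoted pinacol-type rearrangement of a β-mesyloxy alcohol). The ketone stays bound to aluminium until an aqueous tartrate quench, so no enolising base meets the product. The fallback returns to the route at 10.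

Step 10. Hydride delivery could show poor facial selectivity or prefer the α face, leading mainly to the C6 epimer. The fallback accepts that outcome and inverts C6. It sets out from enone 14, whose reduction would then give the 6β-alcohol F2. Mitsunobu reaction of F2 with 4-nitrobenzoic acid (PPh3, DIAD, toluene, 0 °C to rt) should give the 6α-(4-nitrobenzoate) F3 with inversion. Methanolysis with K2CO3 in MeOH then returns to the route at 15.

Step 15. β-Hydride elimination from the isopropyl–palladium intermediate could compete with reductive elimination, leading to reduction of the triflate or to the n-propyl isomer. The fallback joins an sp2 partner that has no such pathway and adds the two hydrogens afterwards. It sets out from triflate 20. Suzuki–Miyaura coupling with isopropenylboronic acid pinacol ester (Pd(dppf)Cl2, K3PO4, dioxane–H2O, 60 °C) should give the 4-isopropenyl triene F4. Hydrogenation with RhCl(PPh3)3 and H2 (1 atm) in benzene should then reduce only the 1,1-disubstituted alkene, the two trisubstituted ring alkenes being much slower with this catalyst. The fallback returns to the route at 22.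

Further compounds
F1 | step 7 | chloro(ethyl)aluminium C6-alkoxide of mesylate 8 | C1C[C@]2(C)[C@@H](O[Si](C)(C)C(C)(C)C)CCC[C@@]2(O[Al](Cl)CC)[C@H](OS(C)(=O)=O)[C@H]1OCc1ccc(OC)cc1
F2 | step 10 | 6β-alcohol, C6 epimer of 15 | C1C[C@]2(C)[C@@H](O[Si](C)(C)C(C)(C)C)CC(C)=C[C@@H](O)[C@@H]2[C@H]1OCc1ccc(OC)cc1
F3 | step 10 | 6α-(4-nitrobenzoate) of 15 | C1C[C@]2(C)[C@@H](O[Si](C)(C)C(C)(C)C)CC(C)=C[C@H](OC(=O)c3ccc(cc3)[N+](=O)[O-])[C@@H]2[C@H]1OCc1ccc(OC)cc1
F4 | step 15 | 4-isopropenyl-3,7-diene (6α-OTES, 10β-OTBS) | C=1C[C@]2(C)[C@@H](O[Si](C)(C)C(C)(C)C)CC(C)=C[C@H](O[Si](CC)(CC)CC)[C@@H]2C=1C(C)=C
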